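**Plan**

- Retrosynthesis: the C14 carboxyl is cut from C8 (CO into a C7=C8 enol triflate of a C8 ketone, itself from a C8=C14 methylene) and C3–H is traced back to C3–OH. Then C4–C5 and C9–C10 are cut together, opening rings A and B to an acyclic epoxy diene. The chain is cut at C9–C11 (alkenyl iodide + alkylborane), C8–C14 (alkyne carbocupration) and C6–C7 (allylic bromide + propargyl unit).
- Forward: geranyl acetate supplies C1–C6, C10 and C18–C20 as an epoxy allylic bromide. Propargylation, silylmethylcupration–iodination and B-alkyl Suzuki coupling with the isobutyraldehyde-derived side chain complete the chain. Rings A and B then form in one operation (ring A first), and the endgame adjusts C3, C8/C14, C18 and C13.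
- Enabling feature: C4, C5, C10 and C9 are contiguous stereocentres on a trans-fused decalin (ring A = C1–C5 + C10, ring B = C5–C10), placed as a chair–chair folded chain with E alkenes at C5=C10 and C8=C9 delivers them. C8 carries an sp2 carbon that an allylsilane terminator leaves as a C8=C14 alkene.
- Stereochemistry: the Sharpless epoxide fixes C3 and, by inversion on opening, C4. Alkene geometry and the two chairs relay this to C5, C10 and C9. C13 is only a carbinol on the way to the ketone.

Key step: step 11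

Remark: abietane numbering is used throughout (C18 = equatorial carbon on C4, C19 = axial methyl on C4, C20 = methyl on C10, C14 = carbon on C8, side chain C11–C12–C13 on C9 with isopropyl on C13). The C13 carbinol is made racemic and carried as both epimers because step 18 oxidizes it, so its configuration is left open in names and SMILES. Every bicyclic compound has 4β-CH3, 4α-C18, 5α-H, 9α-H (side chain 9β, equatorial) and 10β-CH3.

**Route**

Step 1
Reactants: 1 geranyl acetate
Product: 2 (2E,6E)-8-hydroxy-3,7-dimethylocta-2,6-dien-1-yl acetate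
Conditions: SeO2 (cat.), t-BuOOH, salicylic acid (cat.), CH2Cl2, rt
Reagents that add atoms: tert-butyl hydroperoxide, CC(C)(C)OO (oxygen relayed through SeO2)
Why: Riley allylic oxidation (ene reaction then [2,3]-sigmatropic shift) attacks the E-methyl of the terminal trisubstituted alkene, the other alkene being deactivated by the allylic acetate, and the E-CH2OH so formed is the geometry that later makes C18 equatorial.

Step 2
Reactants: 2 (2E,6E)-8-hydroxy-3,7-dimethylocta-2,6-dien-1-yl acetate
Product: 3 (2E)-5-[(2S,3S)-3-(hydroxymethyl)-3-methyloxiran-2-yl]-3-methylpent-2-en-1-yl acetate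
Conditions: Ti(OiPr)4 (cat.), L-(+)-diethyl tartrate (cat.), t-BuOOH, 4 Å molecular sieves, CH2Cl2, −20 °C
Reagents that add atoms: tert-butyl hydroperoxide, CC(C)(C)OO
Why: Sharpless asymmetric epoxidation is confined to the allylic alcohol and, with L-(+)-diethyl tartrate, should deliver oxygen to the face that gives the (2S,3S)-epoxide, which fixes C3 and the configuration from which C4 is derived.

Step 3
Reactants: 3 (2E)-5-[(2S,3S)-3-(hydroxymethyl)-3-methyloxiran-2-yl]-3-methylpent-2-en-1-yl acetate
Product: 4 (2E)-5-[(2S,3S)-3-({[tert-butyl(dimethyl)silyl]oxy}methyl)-3-methyloxiran-2-yl]-3-methylpent-2-en-1-yl acetate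
Conditions: TBSCl, imidazole, DMF, 0 °C → rt
Reagents that add atoms: tert-butyldimethylsilyl chloride, CC(C)(C)[Si](C)(C)Cl
Why: Silylation of the primary alcohol (substitution at silicon with imidazole as base) installs a poorly Lewis-basic, weakly electron-withdrawing ether that will not compete for the Lewis acid in step 11.

Step 4
Reactants: 4 the silyl ether acetate of step 3
Product: 5 (2E)-5-[(2S,3S)-3-({[tert-butyl(dimethyl)silyl]oxy}methyl)-3-methyloxiran-2-yl]-3-methylpent-2-en-1-ol
Conditions: K2CO3 (cat.), MeOH, 0 °C → rt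
Reagents that add atoms: none
Why: Carbonate-catalysed transesterification with methanol frees the allylic alcohol while the epoxide and the silyl ether are inert to methoxide at this temperature.

Step 5
Reactants: 5 the allylic alcohol of step 4
Product: 7 ({(2S,3S)-3-[(3E)-5-bromo-3-methylpent-3-en-1-yl]-2-methyloxiran-2-yl}methoxy)(tert-butyl)dimethylsilane, via allylic mesylate 6 (not isolated)
Conditions: MsCl, Et3N, THF, −40 °C; then LiBr, THF, 0 °C
Reagents that add atoms: lithium bromide, [Li+].[Br-]
Why: Mesylation followed by SN2 displacement with bromide converts the primary allylic alcohol into the bromide without acid, so the epoxide is untouched and the E alkene keeps its geometry.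

Step 6
Reactants: 7 the allylic bromide of step 5; 8 propargyl bromide
Product: 9 tert-butyl(dimethyl)({(2S,3S)-2-methyl-3-[(3E)-3-methyloct-3-en-7-yn-1-yl]oxiran-2-yl}methoxy)silane
Conditions: 8, n-BuLi (2 equiv), TMEDA, Et2O–hexane, −78 °C; then 7, −78 → −20 °C; then H2O
Reagents that add atoms: none
Why: 1,3-Dilithiopropyne, formed from 8 by deprotonation and bromine–lithium exchange, alkylates the allylic bromide at its propargylic carbon in an SN2 reaction (C6–C7 bond) and gives the terminal 1,5-enyne after protonation, the hindered trisubstituted epoxide being inert at low temperature.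

Step 7
Reactants: 9 the enyne of step 6; 10 (trimethylsilyl)methylmagnesium chloride
Product: 12 tert-butyl({(2S,3S)-3-[(3E,7Z)-8-iodo-3-methyl-7-[(trimethylsilyl)methyl]octa-3,7-dien-1-yl]-2-methyloxiran-2-yl}methoxy)dimethylsilane, via alkenylcopper 11 (not isolated)
Conditions: 10, CuBr·SMe2, Et2O–Me2S, −45 °C; then 9, −25 °C; then I2 (1 equiv), THF, −78 → 0 °C
Reagents that add atoms: iodine, [I][I]
Why: Normant carbocupration adds Me3SiCH2–Cu syn across the terminal alkyne with carbon at the internal C8 and copper at C9, and iodinolysis with retention gives the iodide in which iodine is cis to CH2SiMe3 and trans to C7, the geometry needed for an equatorial C9 side chain.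

Step 8
Reactants: 13 isobutyraldehyde; 14 vinylmagnesium bromide
Product: 15 rac-4-methylpent-1-en-3-ol
Conditions: THF, 0 °C; then H2O
Reagents that add atoms: none
Why: Grignard 1,2-addition to the aldehyde builds the C12–C13 bond, and the carbinol is formed racemic, which is immaterial because step 18 oxidizes it.

Step 9
Reactants: 15 rac-4-methylpent-1-en-3-ol
Product: 16 rac-tert-butyl(dimethyl)[(4-methylpent-1-en-3-yl)oxy]silane
Conditions: TBSCl, imidazole, DMF, rt
Reagents that add atoms: tert-butyldimethylsilyl chloride, CC(C)(C)[Si](C)(C)Cl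
Why: Silylation masks the future C13 ketone as an ether that neither binds MeAlCl2 strongly nor acts as a nucleophile in the cation cascade.

Step 10
Reactants: 16 the silyl ether of step 9; 12 the alkenyl iodide of step 7
Product: 18 tert-butyl({(2S,3S)-3-[(3E,7Z)-11-{[tert-butyl(dimethyl)silyl]oxy}-3,12-dimethyl-7-[(trimethylsilyl)methyl]trideca-3,7-dien-1-yl]-2-methyloxiran-2-yl}methoxy)dimethylsilane (both epimers at the silyloxy carbon), via alkylborane 17 (not isolated)
Conditions: 16, 9-BBN, THF, 0 °C → rt; then 12, Pd(dppf)Cl2 (cat.), AsPh3, Cs2CO3, DMF–H2O, rt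
Reagents that add atoms: none
Why: Anti-Markovnikov hydroboration of the terminal alkene and B-alkyl Suzuki–Miyaura coupling with the alkenyl iodide forge C9–C11 with retention of alkene geometry under mildly basic conditions that the epoxide, the allylsilane and the silyl ethers tolerate.

Step 11
Reactants: 18 the epoxy diene of step 10
Product: 19 13,18-bis(tert-butyldimethylsilyloxy)-13,14-seco-abiet-8(14)-en-3β-ol (trans-decalin with equatorial 3β-OH and exocyclic C8=C14 methylene)
Conditions: MeAlCl2 (1.5 equiv), CH2Cl2, −78 °C; then Et3N, H2O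
Reagents that add atoms: none
Why: MeAlCl2 binds the epoxide oxygen and the C4–O bond breaks while C5 of the C5=C10 alkene attacks C4 from the rear; the tertiary C10 cation is captured by C9 of the allylsilane and the β-silyl cation at C8 loses Me3Si (SE2′), which leaves the C8=C14 exocyclic alkene. The closest known reaction type is the Lewis-acid-promoted epoxy-polyene cation–olefin cyclization with allylsilane termination. Ring A closes 6-endo (C4–C5) and ring B closes 6-endo (C9–C10), both through chair transition states. C3 keeps the Sharpless configuration (3β-OH), C4 is set by inversion at the epoxide carbon so that the E-CH2OTBS group becomes equatorial (4α), C5 and C10 by anti addition across the E C5=C10 alkene (trans fusion, 5α-H, 10β-CH3), and C9 by the chair placement of an alkene in which C11 is trans to C7 (side chain equatorial, 9α-H). The step needs opening at C4 and not C3, capture of the C10 cation before proton loss, and a single alkene position in the product; the tertiary epoxide carbon, the nucleophilic allylsilane and the irreversible loss of silicon secure these. Both carbinols are carried as silyl ethers, weakly Lewis-basic and only mildly electron-withdrawing, so that ionization at the oxygen-bearing C4 is slowed as little as possible and no oxygen intercepts a cation.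

Step 12
Reactants: 19 the bicyclic 3β-alcohol of step 11
Product: 20 O-[13,18-bis(tert-butyldimethylsilyloxy)-13,14-seco-abiet-8(14)-en-3β-yl] O-phenyl thiocarbonate
Conditions: PhOC(S)Cl, pyridine, DMAP (cat.), CH2Cl2, rt
Reagents that add atoms: O-phenyl chlorothionoformate, ClC(=S)Oc1ccccc1
Why: Thioacylation of the only free hydroxyl under amine base (no alkoxide) gives the thionocarbonate needed for radical deoxygenation and avoids 1,3-silyl migration from O18 to O3.

Step 13
Reactants: 20 the thionocarbonate of step 12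
Product: 21 13,18-bis(tert-butyldimethylsilyloxy)-13,14-seco-abiet-8(14)-ene
Conditions: Bu3SnH, AIBN (cat.), toluene, 100 °C
Reagents that add atoms: none
Why: Barton–McCombie deoxygenation, in which the Bu3Sn radical adds to C=S, β-scission releases the secondary C3 radical and this abstracts hydrogen from Bu3SnH, with no alkene within reach of that radical.

Step 14
Reactants: 21 the exocyclic alkene of step 13
Product: 23 13,18-bis(tert-butyldimethylsilyloxy)-14-nor-13,14-seco-abietan-8-one, via ozonide 22 (not isolated)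
Conditions: O3, CH2Cl2, −78 °C; then PPh3, −78 °C → rt
Reagents that add atoms: ozone, [O-][O+]=O
Why: Ozonolysis (1,3-dipolar cycloaddition, rearrangement to the ozonide, reduction by PPh3) cleaves the only alkene to the C8 ketone and formaldehyde, and C9 keeps its equatorial side chain, the thermodynamically favoured arrangement next to the ketone.

Step 15
Reactants: 23 the C8 ketone of step 14
Product: 25 13,18-bis(tert-butyldimethylsilyloxy)-14-nor-13,14-seco-abiet-7-en-8-yl trifluoromethanesulfonate, via lithium enolate 24 (not isolated)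
Conditions: LiN(iPr)2, THF, −78 °C; then N-(5-chloropyridin-2-yl)bis(trifluoromethanesulfonyl)imide, −78 → 0 °C
Reagents that add atoms: N-(5-chloropyridin-2-yl)bis(trifluoromethanesulfonyl)imide, FC(F)(F)S(=O)(=O)N(c1ccc(Cl)cn1)S(=O)(=O)C(F)(F)F
Why: Kinetic deprotonation with the hindered amide base removes a proton from the C7 methylene and not the tertiary C9–H beside quaternary C10, and O-sulfonylation of the enolate gives the C7=C8 enol triflate without touching C9.

Step 16
Reactants: 25 the enol triflate of step 15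
Product: 26 13,18-bis(tert-butyldimethylsilyloxy)-13,14-seco-abiet-7-en-14-oic acid
Conditions: Pd(OAc)2 (cat.), dppf, Et3N, CO (1 atm), DMF–H2O, 60 °C; then aq. citric acid
Reagents that add atoms: carbon monoxide, [C-]#[O+]; water, O
Why: Palladium-catalysed hydroxycarbonylation, in which zerovalent palladium inserts into the alkenyl C–O bond, CO inserts and water cleaves the acylpalladium, places the C14 carboxyl on C8 with the alkene fixed at C7=C8.

Step 17
Reactants: 26 the bis-silyl ether acid of step 16
Product: 27 13,18-dihydroxy-13,14-seco-abiet-7-en-14-oic acid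
Conditions: aq. HF, MeCN, rt
Reagents that add atoms: none
Why: Fluoride-driven cleavage of both silyl ethers (strong Si–F bond) in acidic acetonitrile frees the C18 and C13 hydroxyls, and the unsaturated acid is stable to these conditions.

Step 18
Reactants: 27 the dihydroxy acid of step 17
Product: 28 (1R,4aS,5R,8aR)-1,4a-dimethyl-5-(4-methyl-3-oxopentyl)-1,2,3,4,4a,5,8,8a-octahydronaphthalene-1,6-dicarboxylic acid (13-oxo-13,14-seco-abiet-7-ene-14,18-dioic acid, CNP0333046.1)
Conditions: CrO3, H2SO4, H2O, acetone, 0 °C → rt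
Reagents that add atoms: water, O (carboxyl oxygen through the aldehyde hydrate; CrO3, O=[Cr](=O)=O, is the oxidant)
Why: Jones oxidation takes the primary C18 alcohol through the aldehyde hydrate to the acid and the C13 carbinol to the ketone in one operation, which erases the undefined centre, and no epimerizable stereocentre is at risk because C4 is quaternary.

**Compound list**

1 | geranyl acetate, (2E)-3,7-dimethylocta-2,6-dien-1-yl acetate | CC(C)=CCC/C(C)=C/COC(C)=O | starting material
2 | (2E,6E)-8-hydroxy-3,7-dimethylocta-2,6-dien-1-yl acetate | CC(=O)OC/C=C(C)/CC/C=C(C)/CO | intermediate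
3 | (2E)-5-[(2S,3S)-3-(hydroxymethyl)-3-methyloxiran-2-yl]-3-methylpent-2-en-1-yl acetate | CC(=O)OC/C=C(C)/CC[C@@H]1O[C@@]1(C)CO | intermediate
4 | (2E)-5-[(2S,3S)-3-({[tert-butyl(dimethyl)silyl]oxy}methyl)-3-methyloxiran-2-yl]-3-methylpent-2-en-1-yl acetate | CC(=O)OC/C=C(C)/CC[C@@H]1O[C@@]1(C)CO[Si](C)(C)C(C)(C)C | intermediate
5 | (2E)-5-[(2S,3S)-3-({[tert-butyl(dimethyl)silyl]oxy}methyl)-3-methyloxiran-2-yl]-3-methylpent-2-en-1-ol | OC/C=C(C)/CC[C@@H]1O[C@@]1(C)CO[Si](C)(C)C(C)(C)C | intermediate
6 | (2E)-5-[(2S,3S)-3-({[tert-butyl(dimethyl)silyl]oxy}methyl)-3-methyloxiran-2-yl]-3-methylpent-2-en-1-yl methanesulfonate | CS(=O)(=O)OC/C=C(C)/CC[C@@H]1O[C@@]1(C)CO[Si](C)(C)C(C)(C)C | intermediate (not isolated)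
7 | ({(2S,3S)-3-[(3E)-5-bromo-3-methylpent-3-en-1-yl]-2-methyloxiran-2-yl}methoxy)(tert-butyl)dimethylsilane | BrC/C=C(C)/CC[C@@H]1O[C@@]1(C)CO[Si](C)(C)C(C)(C)C | intermediate
8 | propargyl bromide (3-bromoprop-1-yne) | C#CCBr | starting material
9 | tert-butyl(dimethyl)({(2S,3S)-2-methyl-3-[(3E)-3-methyloct-3-en-7-yn-1-yl]oxiran-2-yl}methoxy)silane | C#CCC/C=C(C)/CC[C@@H]1O[C@@]1(C)CO[Si](C)(C)C(C)(C)C | intermediate
10 | (trimethylsilyl)methylmagnesium chloride | C[Si](C)(C)C[Mg]Cl | starting material
11 | alkenylcopper from syn addition to 9 (Cu on C9, cis to CH2SiMe3) | [Cu]/C=C(C[Si](C)(C)C)/CC/C=C(C)/CC[C@@H]1O[C@@]1(C)CO[Si](C)(C)C(C)(C)C | intermediate (not isolated)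
12 | tert-butyl({(2S,3S)-3-[(3E,7Z)-8-iodo-3-methyl-7-[(trimethylsilyl)methyl]octa-3,7-dien-1-yl]-2-methyloxiran-2-yl}methoxy)dimethylsilane | I/C=C(C[Si](C)(C)C)/CC/C=C(C)/CC[C@@H]1O[C@@]1(C)CO[Si](C)(C)C(C)(C)C | intermediate
13 | isobutyraldehyde (2-methylpropanal) | CC(C)C=O | starting material
14 | vinylmagnesium bromide | C=C[Mg]Br | starting material
15 | rac-4-methylpent-1-en-3-ol | CC(C)C(O)C=C | intermediate
16 | rac-tert-butyl(dimethyl)[(4-methylpent-1-en-3-yl)oxy]silane | CC(C)C(O[Si](C)(C)C(C)(C)C)C=C | intermediate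
17 | rac-9-(3-{[tert-butyl(dimethyl)silyl]oxy}-4-methylpentyl)-9-borabicyclo[3.3.1]nonane | CC(C)C(O[Si](C)(C)C(C)(C)C)CCB1C2CCCC1CCC2 | intermediate (not isolated)
18 | tert-butyl({(2S,3S)-3-[(3E,7Z)-11-{[tert-butyl(dimethyl)silyl]oxy}-3,12-dimethyl-7-[(trimethylsilyl)methyl]trideca-3,7-dien-1-yl]-2-methyloxiran-2-yl}methoxy)dimethylsilane, both epimers at the silyloxy carbon (C13) | CC(C)C(O[Si](C)(C)C(C)(C)C)CC/C=C(C[Si](C)(C)C)/CC/C=C(C)/CC[C@@H]1O[C@@]1(C)CO[Si](C)(C)C(C)(C)C | intermediate
19 | 13,18-bis(tert-butyldimethylsilyloxy)-13,14-seco-abiet-8(14)-en-3β-ol, both C13 epimers | CC(C)C(O[Si](C)(C)C(C)(C)C)CC[C@H]1C(=C)CC[C@@H]2[C@]1(C)CC[C@H](O)[C@@]2(C)CO[Si](C)(C)C(C)(C)C | intermediate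
20 | O-[13,18-bis(tert-butyldimethylsilyloxy)-13,14-seco-abiet-8(14)-en-3β-yl] O-phenyl thiocarbonate, both C13 epimers | CC(C)C(O[Si](C)(C)C(C)(C)C)CC[C@H]1C(=C)CC[C@@H]2[C@]1(C)CC[C@H](OC(=S)Oc3ccccc3)[C@@]2(C)CO[Si](C)(C)C(C)(C)C | intermediate
21 | 13,18-bis(tert-butyldimethylsilyloxy)-13,14-seco-abiet-8(14)-ene, both C13 epimers | CC(C)C(O[Si](C)(C)C(C)(C)C)CC[C@H]1C(=C)CC[C@@H]2[C@]1(C)CCC[C@@]2(C)CO[Si](C)(C)C(C)(C)C | intermediate
22 | spiro-1,2,4-trioxolane (ozonide) across C8 and C14 of 21 | CC(C)C(O[Si](C)(C)C(C)(C)C)CC[C@H]1C3(OCOO3)CC[C@@H]2[C@]1(C)CCC[C@@]2(C)CO[Si](C)(C)C(C)(C)C | intermediate (not isolated)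
23 | 13,18-bis(tert-butyldimethylsilyloxy)-14-nor-13,14-seco-abietan-8-one, both C13 epimers | CC(C)C(O[Si](C)(C)C(C)(C)C)CC[C@H]1C(=O)CC[C@@H]2[C@]1(C)CCC[C@@]2(C)CO[Si](C)(C)C(C)(C)C | intermediate
24 | lithium C7=C8 enolate of 23 | CC(C)C(O[Si](C)(C)C(C)(C)C)CC[C@H]1C(O[Li])=CC[C@@H]2[C@]1(C)CCC[C@@]2(C)CO[Si](C)(C)C(C)(C)C | intermediate (not isolated)
25 | 13,18-bis(tert-butyldimethylsilyloxy)-14-nor-13,14-seco-abiet-7-en-8-yl trifluoromethanesulfonate, both C13 epimers | CC(C)C(O[Si](C)(C)C(C)(C)C)CC[C@H]1C(OS(=O)(=O)C(F)(F)F)=CC[C@@H]2[C@]1(C)CCC[C@@]2(C)CO[Si](C)(C)C(C)(C)C | intermediate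
26 | 13,18-bis(tert-butyldimethylsilyloxy)-13,14-seco-abiet-7-en-14-oic acid, both C13 epimers | CC(C)C(O[Si](C)(C)C(C)(C)C)CC[C@H]1C(C(=O)O)=CC[C@@H]2[C@]1(C)CCC[C@@]2(C)CO[Si](C)(C)C(C)(C)C | intermediate
27 | 13,18-dihydroxy-13,14-seco-abiet-7-en-14-oic acid, both C13 epimers | CC(C)C(O)CC[C@H]1C(C(=O)O)=CC[C@@H]2[C@]1(C)CCC[C@@]2(C)CO | intermediate
28 | (1R,4aS,5R,8aR)-1,4a-dimethyl-5-(4-methyl-3-oxopentyl)-1,2,3,4,4a,5,8,8a-octahydronaphthalene-1,6-dicarboxylic acid | CC(C)C(=O)CC[C@H]1C(C(=O)O)=CC[C@@H]2[C@]1(C)CCC[C@@]2(C)C(=O)O | target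

**Step count**

Total: 18 steps. Longest linear sequence: 16 steps from geranyl acetate (steps 1–7 and 10–18); steps 8–9 make the side chain.

**Steps most likely to fail**

Step 11. The silyloxymethyl group on C4 retards ionization of the epoxide. Lewis-acid-induced rearrangement of the epoxide to a carbonyl compound, or proton loss from the C10 cation after ring A has closed, may therefore outrun the second ring closure.

The fallback opens the same epoxide by a radical instead of a cation; it sets out from alkyne 9 and comes back at 19. Carbocupration of 9 with the methylcopper reagent from MeMgBr and CuBr·SMe2 (Et2O–Me2S, −25 °C), then iodinolysis, would give tert-butyl({(2S,3S)-3-[(3E,7E)-8-iodo-3,7-dimethylocta-3,7-dien-1-yl]-2-methyloxiran-2-yl}methoxy)dimethylsilane F1. B-alkyl Suzuki–Miyaura coupling of F1 with alkylborane 17 under the conditions of step 10 would give the methyl-terminated epoxy diene tert-butyl({(2S,3S)-3-[(3E,7E)-11-{[tert-butyl(dimethyl)silyl]oxy}-3,7,12-trimethyltrideca-3,7-dien-1-yl]-2-methyloxiran-2-yl}methoxy)dimethylsilane F2. Cp2TiCl, a trivalent titanium reagent generated from Cp2TiCl2 and Mn dust in THF at rt, would open the epoxide homolytically at C4. The tertiary radical should close rings A and B by two 6-endo additions through the same chair–chair fold, and the C8 radical is expected to end by loss of a hydrogen atom from the C14 methyl, which would give 19 directly. This path does not depend on cation stability at C4. Its cost is that C4 is then set by the equatorial preference of the larger CH2OTBS group and not by inversion.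

Step 7. The slow carbocupration exposes the epoxide for hours to magnesium halide, which may open or rearrange it, and the addition itself may stall on this functionalized alkyne.

The fallback runs the organocopper chemistry before the epoxide exists; it sets out from 2 and comes back at 18.
- Silylation of 2 (TBSCl, imidazole) would give (2E,6E)-8-{[tert-butyl(dimethyl)silyl]oxy}-3,7-dimethylocta-2,6-dien-1-yl acetate F3.
- Methanolysis (K2CO3, MeOH) would give (2E,6E)-8-{[tert-butyl(dimethyl)silyl]oxy}-3,7-dimethylocta-2,6-dien-1-ol F4.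
- Appel bromination (CBr4, PPh3, CH2Cl2, 0 °C) would give {[(2E,6E)-8-bromo-2,6-dimethylocta-2,6-dien-1-yl]oxy}(tert-butyl)dimethylsilane F5.
- Propargylation as in step 6 would give tert-butyl{[(2E,6E)-2,6-dimethylundeca-2,6-dien-10-yn-1-yl]oxy}dimethylsilane F6.
- Carbocupration–iodinolysis as in step 7, now on a substrate without an epoxide, would give tert-butyl{[(2E,6E,10Z)-11-iodo-2,6-dimethyl-10-[(trimethylsilyl)methyl]undeca-2,6,10-trien-1-yl]oxy}dimethylsilane F7.
- Coupling with alkylborane 17 as in step 10 would give tert-butyl{[(2E,6E,10Z)-14-{[tert-butyl(dimethyl)silyl]oxy}-2,6,15-trimethyl-10-[(trimethylsilyl)methyl]hexadeca-2,6,10-trien-1-yl]oxy}dimethylsilane F8.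
- Pyridine-buffered HF·pyridine in THF at 0 °C should remove the primary allylic silyl ether well before the hindered secondary one, giving (2E,6E,10Z)-14-{[tert-butyl(dimethyl)silyl]oxy}-2,6,15-trimethyl-10-[(trimethylsilyl)methyl]hexadeca-2,6,10-trien-1-ol F9.
- Sharpless epoxidation with L-(+)-diethyl tartrate, which touches only the allylic alcohol, would give {(2S,3S)-3-[(3E,7Z)-11-{[tert-butyl(dimethyl)silyl]oxy}-3,12-dimethyl-7-[(trimethylsilyl)methyl]trideca-3,7-dien-1-yl]-2-methyloxiran-2-yl}methanol F10.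
- Silylation (TBSCl, imidazole) would then give 18.

Step 16. Oxidative addition and CO insertion at the hindered C8 triflate may be slow, so that hydrolysis of the triflate back to the ketone in the aqueous base takes over.

The fallback is a Shapiro carboxylation that needs neither triflate nor palladium; it sets out from ketone 23 and comes back at 26. Condensation of 23 with 2,4,6-triisopropylbenzenesulfonyl hydrazide (THF, cat. acid) would give the 2,4,6-triisopropylbenzenesulfonylhydrazone of 13,18-bis(tert-butyldimethylsilyloxy)-14-nor-13,14-seco-abietan-8-one F11. Treatment with n-BuLi (2 equiv) in THF–TMEDA from −78 to 0 °C should deprotonate C7, expel sulfinate and dinitrogen, and leave the C8 alkenyllithium with the C7=C8 alkene. Quenching with CO2 and acidification would give acid 26.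

Further compounds
F1 | step 11 | tert-butyl({(2S,3S)-3-[(3E,7E)-8-iodo-3,7-dimethylocta-3,7-dien-1-yl]-2-methyloxiran-2-yl}methoxy)dimethylsilane | I/C=C(C)/CC/C=C(C)/CC[C@@H]1O[C@@]1(C)CO[Si](C)(C)C(C)(C)C
F2 | step 11 | tert-butyl({(2S,3S)-3-[(3E,7E)-11-{[tert-butyl(dimethyl)silyl]oxy}-3,7,12-trimethyltrideca-3,7-dien-1-yl]-2-methyloxiran-2-yl}methoxy)dimethylsilane, both epimers at the silyloxy carbon | CC(C)C(O[Si](C)(C)C(C)(C)C)CC/C=C(C)/CC/C=C(C)/CC[C@@H]1O[C@@]1(C)CO[Si](C)(C)C(C)(C)C
F3 | step 7 | (2E,6E)-8-{[tert-butyl(dimethyl)silyl]oxy}-3,7-dimethylocta-2,6-dien-1-yl acetate | CC(=O)OC/C=C(C)/CC/C=C(C)/CO[Si](C)(C)C(C)(C)C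
F4 | step 7 | (2E,6E)-8-{[tert-butyl(dimethyl)silyl]oxy}-3,7-dimethylocta-2,6-dien-1-ol | OC/C=C(C)/CC/C=C(C)/CO[Si](C)(C)C(C)(C)C
F5 | step 7 | {[(2E,6E)-8-bromo-2,6-dimethylocta-2,6-dien-1-yl]oxy}(tert-butyl)dimethylsilane | BrC/C=C(C)/CC/C=C(C)/CO[Si](C)(C)C(C)(C)C
F6 | step 7 | tert-butyl{[(2E,6E)-2,6-dimethylundeca-2,6-dien-10-yn-1-yl]oxy}dimethylsilane | C#CCC/C=C(C)/CC/C=C(C)/CO[Si](C)(C)C(C)(C)C
F7 | step 7 | tert-butyl{[(2E,6E,10Z)-11-iodo-2,6-dimethyl-10-[(trimethylsilyl)methyl]undeca-2,6,10-trien-1-yl]oxy}dimethylsilane | I/C=C(C[Si](C)(C)C)/CC/C=C(C)/CC/C=C(C)/CO[Si](C)(C)C(C)(C)C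
F8 | step 7 | tert-butyl{[(2E,6E,10Z)-14-{[tert-butyl(dimethyl)silyl]oxy}-2,6,15-trimethyl-10-[(trimethylsilyl)methyl]hexadeca-2,6,10-trien-1-yl]oxy}dimethylsilane, both epimers at C14 | CC(C)C(O[Si](C)(C)C(C)(C)C)CC/C=C(C[Si](C)(C)C)/CC/C=C(C)/CC/C=C(C)/CO[Si](C)(C)C(C)(C)C
F9 | step 7 | (2E,6E,10Z)-14-{[tert-butyl(dimethyl)silyl]oxy}-2,6,15-trimethyl-10-[(trimethylsilyl)methyl]hexadeca-2,6,10-trien-1-ol, both epimers at C14 | CC(C)C(O[Si](C)(C)C(C)(C)C)CC/C=C(C[Si](C)(C)C)/CC/C=C(C)/CC/C=C(C)/CO
F10 | step 7 | {(2S,3S)-3-[(3E,7Z)-11-{[tert-butyl(dimethyl)silyl]oxy}-3,12-dimethyl-7-[(trimethylsilyl)methyl]trideca-3,7-dien-1-yl]-2-methyloxiran-2-yl}methanol, both epimers at the silyloxy carbon | CC(C)C(O[Si](C)(C)C(C)(C)C)CC/C=C(C[Si](C)(C)C)/CC/C=C(C)/CC[C@@H]1O[C@@]1(C)CO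
F11 | step 16 | 2,4,6-triisopropylbenzenesulfonylhydrazone of 13,18-bis(tert-butyldimethylsilyloxy)-14-nor-13,14-seco-abietan-8-one | CC(C)C(O[Si](C)(C)C(C)(C)C)CC[C@H]1C(=NNS(=O)(=O)c3c(C(C)C)cc(C(C)C)cc3C(C)C)CC[C@@H]2[C@]1(C)CCC[C@@]2(C)CO[Si](C)(C)C(C)(C)C
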